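**Retrosynthetic overview**

1. Target 22 ⇐ 21 ⇐ 20 ⇐ 19: the free phenols (BCl3) and the two formyl groups (Rieche) come last, and C4–H comes from ionic deoxygenation of a tertiary benzylic carbinol.
2. Key disconnection C3–C4 of the pyran ring (O1–C2–C3–C4–C4a–C8a). C3 is a methyl-bearing quaternary carbon bonded directly to benzylic C4 and cis-fused to the cyclopentane, so it is made as a tertiary radical from an exocyclic C3=CH2 that adds to the carbonyl carbon of an ortho isovaleryl group held on C2 through O1 (18 ⇒ 19).
3. O1–C8a by SNAr of allylic alkoxide 10 on symmetrical, non-enolisable 2,6-difluoro-4-methoxybenzonitrile 11; the nitrile is then converted into the isobutyl ketone.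
4. 10 ⇐ spiro[4.5]decenone 8 (α-methylenation, Luche reduction) ⇐ acid-triggered ring expansion of a dienyl cyclobutanol ⇐ Shapiro coupling of trans-dihydrocarvone with cyclobutanone ⇐ (R)-carvone.
5. Ring order: cyclohexene (from carvone) → spiro cyclopentane (ring expansion) → arene attached (SNAr) → pyran (key step).

Key step: step 11

Remark: chroman numbering (O1, C2, C3, C4, C4a, C5–C8, C8a) is used for the tricyclic core and spiro[4.5]decane numbering (C1–C10) for the terpene unit; compounds 4, 11 and 16, 2,4,6-triisopropylbenzenesulfonohydrazide and the other reagents are taken as purchased.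

**Route**

Step 1
Reactants: 1 (R)-(−)-carvone
Product: 2 (2R,5R)-2-methyl-5-(prop-1-en-2-yl)cyclohexan-1-one (trans-dihydrocarvone)
Conditions: L-Selectride, THF, −78 °C; H2O; then NaOMe (cat.), MeOH, rt
Reagents that add atoms: none
Why: Conjugate hydride reduction of the enone by the bulky borohydride leaves the isolated isopropenyl group alone, and base equilibration of the epimerisable C2 should place the methyl trans to the C5 substituent (both equatorial), so that the C5 stereocentre of carvone is relayed to C2 (2R).

Step 2
Reactants: 2 (2R,5R)-2-methyl-5-(prop-1-en-2-yl)cyclohexan-1-one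
Product: 3 (E)-2,4,6-triisopropylbenzenesulfonyl hydrazone of 2
Conditions: TrisNHNH2, HCl (cat.), MeOH, rt; recrystallisation
Reagents that add atoms: 2,4,6-triisopropylbenzenesulfonohydrazide, CC(C)c1cc(C(C)C)c(S(=O)(=O)NN)c(C(C)C)c1
Why: Acid-catalysed hydrazone condensation gives the crystalline trisylhydrazone with the sulfonamide anti to the methyl-bearing carbon, and recrystallisation should remove the minor C2 epimer, which matters because the two C2 series become enantiomers once C5 is made trigonal in step 4.

Step 3
Reactants: 3 trisylhydrazone of trans-dihydrocarvone; 4 cyclobutanone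
Product: 6 1-[(3R,6R)-6-methyl-3-(prop-1-en-2-yl)cyclohex-1-en-1-yl]cyclobutan-1-ol, via vinyllithium 5 (not isolated)
Conditions: n-BuLi (2.2 equiv), TMEDA, THF, −78 → 0 °C; then 4, −78 °C
Reagents that add atoms: none
Why: Shapiro reaction in which the hydrazone dianion forms at the less substituted α-CH2 syn to the sulfonamide, loses sulfinate and N2 to give vinyllithium 5 with the methyl-bearing stereocentre untouched, and 5 then adds 1,2 to the strained carbonyl of cyclobutanone.

Step 4
Reactants: 6 1-[(3R,6R)-6-methyl-3-(prop-1-en-2-yl)cyclohex-1-en-1-yl]cyclobutan-1-ol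
Product: 8 (5R,10R)-10-methyl-7-(propan-2-yl)spiro[4.5]dec-6-en-1-one, via conjugated isopropylidene diene 7 (not isolated)
Conditions: p-TsOH·H2O (10 mol %), CH2Cl2, 0 °C → rt, stopped at full conversion
Reagents that add atoms: none
Why: Vinylogous protio-semipinacol ring expansion in which the acid protonates the isopropenyl group (the ring alkene is deactivated by the adjacent carbinol), the tertiary cation relays by 1,2-hydride shift or by loss and return of a proton through diene 7 to the tertiary allyl cation, and a cyclobutane C–C bond then migrates to the carbinol-bearing terminus on the face anti to the pseudoaxial neighbouring methyl, which releases ring strain, forms the ketone, leaves the alkene at C6=C7 and should set the spiro centre with the carbonyl carbon cis to the C10 methyl (5R).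

Step 5
Reactants: 8 (5R,10R)-10-methyl-7-(propan-2-yl)spiro[4.5]dec-6-en-1-one
Product: 9 (5R,10R)-10-methyl-2-methylidene-7-(propan-2-yl)spiro[4.5]dec-6-en-1-one
Conditions: (CH2O)n, i-Pr2NH·TFA, THF, reflux; used directly in step 6
Reagents that add atoms: paraformaldehyde (formaldehyde), C=O
Why: Mannich-type α-methylenation (iminium formation, C–C bond formation at the enol, then β-elimination of the amine) can occur only at C2 because the other α-carbon is the quaternary spiro centre.

Step 6
Reactants: 9 (5R,10R)-10-methyl-2-methylidene-7-(propan-2-yl)spiro[4.5]dec-6-en-1-one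
Product: 10 (1R,5R,10R)-10-methyl-2-methylidene-7-(propan-2-yl)spiro[4.5]dec-6-en-1-ol
Conditions: NaBH4, CeCl3·7H2O, MeOH, −78 °C
Reagents that add atoms: none
Why: Luche reduction gives 1,2-reduction of the exocyclic enone, and hydride should attack the carbonyl from the face of the vinylic C6–H arm of the spiro ring, away from the C10 arm whose methyl lies next to the carbonyl, so that the new C1–O bond is syn to C10 (1R).

Step 7
Reactants: 10 (1R,5R,10R)-10-methyl-2-methylidene-7-(propan-2-yl)spiro[4.5]dec-6-en-1-ol; 11 2,6-difluoro-4-methoxybenzonitrile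
Product: 13 2,4-dimethoxy-6-{[(1R,5R,10R)-10-methyl-2-methylidene-7-(propan-2-yl)spiro[4.5]dec-6-en-1-yl]oxy}benzonitrile, via monofluoro aryl ether nitrile 12 (not isolated)
Conditions: KHMDS, THF, 0 °C; 11, 0 °C → rt; then NaOMe, MeOH, 50 °C
Reagents that add atoms: sodium methoxide, [Na+].[O-]C
Why: Nucleophilic aromatic substitution (addition–elimination) in which the potassium alkoxide displaces a fluoride ortho to the nitrile with retention at the carbinol carbon, the arene cannot enolise and its two fluorides are equivalent so no regioisomer can arise, and methoxide then displaces the second fluoride, which is still activated by the ortho nitrile and is only meta to the two alkoxy groups.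

Step 8
Reactants: 13 2,4-dimethoxy-6-(spirodecenyloxy)benzonitrile
Product: 15 2,4-dimethoxy-6-{[(1R,5R,10R)-10-methyl-2-methylidene-7-(propan-2-yl)spiro[4.5]dec-6-en-1-yl]oxy}benzaldehyde, via aldimine 14 (not isolated)
Conditions: DIBAL-H, toluene, −78 → 0 °C; aq. Rochelle salt; then aq. citric acid, rt
Reagents that add atoms: water, O
Why: DIBAL-H adds one hydride to the nitrile to give an N-aluminated aldimine that is not reduced further, and mild aqueous hydrolysis releases the aldehyde while the allylic aryl ether and both alkenes are inert to the reagent.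

Step 9
Reactants: 15 2,4-dimethoxy-6-(spirodecenyloxy)benzaldehyde; 16 isobutylmagnesium bromide
Product: 17 1-(2,4-dimethoxy-6-{[(1R,5R,10R)-10-methyl-2-methylidene-7-(propan-2-yl)spiro[4.5]dec-6-en-1-yl]oxy}phenyl)-3-methylbutan-1-ol (both carbinol epimers)
Conditions: THF, −78 → 0 °C; H2O
Reagents that add atoms: none
Why: Grignard 1,2-addition to the non-enolisable aldehyde installs the isobutyl group, and the new carbinol centre is of no consequence because it is oxidised in the next step.

Step 10
Reactants: 17 benzylic alcohol (both epimers)
Product: 18 1-(2,4-dimethoxy-6-{[(1R,5R,10R)-10-methyl-2-methylidene-7-(propan-2-yl)spiro[4.5]dec-6-en-1-yl]oxy}phenyl)-3-methylbutan-1-one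
Conditions: TPAP (5 mol %), NMO, 4 Å MS, CH2Cl2, rt
Reagents that add atoms: none
Why: Ley–Griffith oxidation converts the secondary benzylic alcohol into the aryl ketone under neutral conditions that spare the acid-sensitive allylic aryl ether and the alkenes.

Step 11
Reactants: 18 ortho-isovaleryl 3,5-dimethoxyphenyl ether of the spiro 2-methylidenecyclopentanol
Product: 19 cis-fused 4-isobutyl-5,7-dimethoxy-3-methylchroman-4-ol with the 2,3-annulated spiro cyclopentane (2S,3R,4R as drawn)
Conditions: Fe(acac)3 (0.5 equiv), PhSiH3 (3 equiv, slow addition), degassed EtOH, 60 °C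
Reagents that add atoms: none
Why: The iron hydride formed from Fe(acac)3 and the silane in ethanol transfers a hydrogen atom to the terminal carbon of the exocyclic methylene (Markovnikov), which creates the C3 methyl group and a tertiary radical at C3; this nucleophilic radical adds to the carbonyl carbon of the ortho isovaleryl group, and the resulting tertiary alkoxy radical is reduced by iron(II)/silane and protonated by the solvent, which makes the addition irreversible. The closest known reaction type is the iron-hydride hydrogen-atom-transfer reductive cyclisation of alkene-tethered ketones to tertiary cycloalkanols. The pyran ring (O1–C2–C3–C4–C4a–C8a) closes 6-exo-trig onto the C=O group with formation of the C3–C4 bond. The C3 stereocentre is controlled by the one-atom O1 tether from C2, because the ketone can reach the radical only on the face syn to the C2–O bond, so the rings are cis-fused with the C3 methyl cis to C2–H; the C4 carbinol centre needs no control because it is ionised in step 12 (the epimer with isobutyl pseudoaxial and syn to the C3 methyl is expected to prevail). The step needs hydrogen-atom transfer to the 1,1-disubstituted alkene in preference to the hindered trisubstituted ring alkene, which the lower substitution and better accessibility of the methylene should secure, and it needs cyclisation to outrun reduction of the tertiary radical, which the six-membered transition state, hydrogen-bond activation of the carbonyl by the protic solvent and slow addition of the silane should secure.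

Step 12
Reactants: 19 tertiary benzylic carbinol
Product: 20 cis-fused (2R,3S,4R)-4-isobutyl-5,7-dimethoxy-3-methylchroman with the 2,3-annulated spiro cyclopentane
Conditions: Et3SiH (5 equiv), TFA (3 equiv), CH2Cl2, −40 → 0 °C
Reagents that add atoms: none
Why: Ionic hydrogenation in which acid ionises the tertiary carbinol to a benzylic cation stabilised by the ortho and para oxygen substituents far more readily than it protonates the trisubstituted alkene at this temperature, and triethylsilane should deliver hydride to C4 from the convex face that carries the C3 methyl and C2–H, anti to the pseudoaxial C3–CH2 bond and away from the cyclopentane and spiro ring, so that isobutyl ends trans to the C3 methyl (4R).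

Step 13
Reactants: 20 5,7-dimethoxychroman
Product: 21 cis-fused (2R,3S,4R)-4-isobutyl-5,7-dimethoxy-3-methylchroman-6,8-dicarbaldehyde with the 2,3-annulated spiro cyclopentane
Conditions: Cl2CHOMe (6 equiv), TiCl4 (6 equiv), CH2Cl2, −78 → 0 °C; cold aq. NaHCO3
Reagents that add atoms: dichloromethyl methyl ether, COC(Cl)Cl; water, O
Why: Rieche formylation in which the titanium-activated dichloromethyl ether attacks the only two free ring positions C6 and C8, each ortho or para to all three oxygen substituents, and hydrolysis of the α-chloro ethers on work-up gives the dialdehyde, with excess reagent used because the first formyl group deactivates the ring.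

Step 14
Reactants: 21 5,7-dimethoxychroman-6,8-dicarbaldehyde
Product: 22 CNP0121396.1, the 5,7-dihydroxy-6,8-dicarbaldehyde (target)
Conditions: BCl3 (6 equiv), CH2Cl2, −78 → 0 °C; H2O
Reagents that add atoms: none
Why: Chelation-assisted demethylation in which BCl3 binds each formyl oxygen together with the neighbouring methoxy oxygen and chloride cleaves the O–CH3 bonds, while the O1–C2 ether should survive because C2 is a secondary carbon flanked by two quaternary centres and cannot undergo SN2 cleavage.

**Compound list**

1 | (R)-(−)-carvone | CC1=CC[C@H](CC1=O)C(C)=C | starting material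
2 | (2R,5R)-2-methyl-5-(prop-1-en-2-yl)cyclohexan-1-one | C[C@@H]1CC[C@H](CC1=O)C(C)=C | intermediate
3 | (E)-2,4,6-triisopropylbenzenesulfonyl hydrazone of 2 | C[C@@H]1CC[C@H](C/C1=N\NS(=O)(=O)c2c(C(C)C)cc(C(C)C)cc2C(C)C)C(C)=C | intermediate
4 | cyclobutanone | O=C1CCC1 | starting material
5 | [(3R,6R)-6-methyl-3-(prop-1-en-2-yl)cyclohex-1-en-1-yl]lithium | C[C@@H]1CC[C@H](C=C1[Li])C(C)=C | intermediate (not isolated)
6 | 1-[(3R,6R)-6-methyl-3-(prop-1-en-2-yl)cyclohex-1-en-1-yl]cyclobutan-1-ol | C[C@@H]1CC[C@H](C=C1C2(O)CCC2)C(C)=C | intermediate
7 | 1-[(6R)-6-methyl-3-(propan-2-ylidene)cyclohex-1-en-1-yl]cyclobutan-1-ol | C[C@@H]1CCC(=C(C)C)C=C1C2(O)CCC2 | intermediate (not isolated)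
8 | (5R,10R)-10-methyl-7-(propan-2-yl)spiro[4.5]dec-6-en-1-one | O=C1CCC[C@@]12C=C(C(C)C)CC[C@H]2C | intermediate
9 | (5R,10R)-10-methyl-2-methylidene-7-(propan-2-yl)spiro[4.5]dec-6-en-1-one | O=C1C(=C)CC[C@@]12C=C(C(C)C)CC[C@H]2C | intermediate
10 | (1R,5R,10R)-10-methyl-2-methylidene-7-(propan-2-yl)spiro[4.5]dec-6-en-1-ol | O[C@@H]1C(=C)CC[C@@]12C=C(C(C)C)CC[C@H]2C | intermediate
11 | 2,6-difluoro-4-methoxybenzonitrile | N#Cc1c(F)cc(OC)cc1F | starting material
12 | 2-fluoro-4-methoxy-6-(spirodecenyloxy)benzonitrile (spirodecenyl as in 10) | N#Cc1c(F)cc(OC)cc1O[C@@H]1C(=C)CC[C@@]12C=C(C(C)C)CC[C@H]2C | intermediate (not isolated)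
13 | 2,4-dimethoxy-6-(spirodecenyloxy)benzonitrile | N#Cc1c(OC)cc(OC)cc1O[C@@H]1C(=C)CC[C@@]12C=C(C(C)C)CC[C@H]2C | intermediate
14 | 2,4-dimethoxy-6-(spirodecenyloxy)benzaldimine | N=Cc1c(OC)cc(OC)cc1O[C@@H]1C(=C)CC[C@@]12C=C(C(C)C)CC[C@H]2C | intermediate (not isolated)
15 | 2,4-dimethoxy-6-(spirodecenyloxy)benzaldehyde | O=Cc1c(OC)cc(OC)cc1O[C@@H]1C(=C)CC[C@@]12C=C(C(C)C)CC[C@H]2C | intermediate
16 | isobutylmagnesium bromide | CC(C)C[Mg]Br | starting material
17 | 1-[2,4-dimethoxy-6-(spirodecenyloxy)phenyl]-3-methylbutan-1-ol, both carbinol epimers | CC(C)CC(O)c1c(OC)cc(OC)cc1O[C@@H]1C(=C)CC[C@@]12C=C(C(C)C)CC[C@H]2C | intermediate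
18 | 1-[2,4-dimethoxy-6-(spirodecenyloxy)phenyl]-3-methylbutan-1-one (key-step precursor) | CC(C)CC(=O)c1c(OC)cc(OC)cc1O[C@@H]1C(=C)CC[C@@]12C=C(C(C)C)CC[C@H]2C | intermediate
19 | cis-fused 4-isobutyl-5,7-dimethoxy-3-methylchroman-4-ol, 2,3-annulated with the cyclopentane that is spiro-linked to the 3-isopropyl-6-methylcyclohex-2-ene ring (key-step product) | CC(C)C[C@]1(O)c2c(OC)cc(OC)cc2O[C@@H]2[C@@]1(C)CC[C@@]21C=C(C(C)C)CC[C@H]1C | intermediate
20 | cis-fused (2R,3S,4R)-4-isobutyl-5,7-dimethoxy-3-methylchroman, same annulation; C4-isobutyl trans to C3-methyl | CC(C)C[C@H]1c2c(OC)cc(OC)cc2O[C@@H]2[C@@]1(C)CC[C@@]21C=C(C(C)C)CC[C@H]1C | intermediate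
21 | 6,8-dicarbaldehyde of 20 | CC(C)C[C@H]1c2c(OC)c(C=O)c(OC)c(C=O)c2O[C@@H]2[C@@]1(C)CC[C@@]21C=C(C(C)C)CC[C@H]1C | intermediate
22 | CNP0121396.1, the 5,7-dihydroxy-6,8-dicarbaldehyde | CC(C)C[C@H]1c2c(O)c(C=O)c(O)c(C=O)c2O[C@@H]2[C@@]1(C)CC[C@@]21C=C(C(C)C)CC[C@H]1C | target

**Step count and risks**

Total step count: 14. Longest linear sequence: 14 steps, from 1 to 22; compounds 4, 11 and 16 enter as purchased materials.

The three steps most likely to fail:

Step 11 (key step). The tertiary C3 radical may be reduced before it adds, which would give plain hydrogenation of the methylene. Addition to the hindered, di-ortho-substituted ketone may also revert faster than the alkoxy radical is reduced, and hydrogen-atom transfer to the ring alkene may compete. The fallback sets out from aldehyde 15. An N-heterocyclic-carbene-catalysed intramolecular hydroacylation (N-mesityl thiazolium precatalyst, DBU, 1,4-dioxane, 120 °C) adds the acyl anion equivalent across the 1,1-disubstituted alkene in a concerted ene-type step. This forms the same C3–C4 bond and the C3 methyl and gives the cis-fused 5,7-dimethoxy-3-methylchroman-4-one F1. Addition of the isobutylcerium reagent (16, CeCl3, THF, −78 °C) to the non-enolisable ketone of F1 from the convex face then gives 19 (its C4 epimer would give the same cation), and the route continues at step 12.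

Step 4. Protonation of the ring alkene next to the carbinol may lead to ring expansion without the C6=C7 alkene. The acid may also move the product alkene, loss of the proton next to the cation may erode the methyl stereocentre, and the 1,2-shift may show low facial selectivity. The fallback sets out from 2 and builds the quaternary centre by enolate alkylation instead:
- Hydrogenation of the isopropenyl group (H2, (Ph3P)3RhCl, benzene) gives (2R,5R)-2-methyl-5-(propan-2-yl)cyclohexan-1-one F2.
- Kinetic enolisation on the CH2 side and triflation (LDA, THF, −78 °C; PhNTf2) gives the enol triflate F3.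
- Palladium-catalysed methoxycarbonylation (Pd(OAc)2, PPh3, CO, MeOH, Et3N, DMF) gives the enoate F4.
- γ-Deprotonation (LDA, HMPA, THF, −78 °C) and α-allylation of the extended dienolate with allyl bromide, anti to the neighbouring methyl, gives the β,γ-unsaturated ester F5 with the quaternary centre and the alkene already at the isopropyl-bearing carbon.
- DIBAL-H (CH2Cl2, −78 °C) gives the aldehyde F6.
- Rhodium(I)-catalysed intramolecular hydroacylation of this 4-pentenal ([Rh(dppe)]BF4, CH2Cl2, rt) closes the cyclopentanone and returns to the route at 8.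

Step 13. TiCl4 and the HCl formed may hydrochlorinate or shift the trisubstituted ring alkene, and the second formylation may stall at the mono-aldehyde. The fallback sets out from 20. Bromination of both free ring positions (NBS, 2 equiv, MeCN, 0 °C, dark) gives the 6,8-dibromide F7. Double bromine–lithium exchange (t-BuLi, 4 equiv, THF, −78 °C) followed by DMF gives 21 without protic or Lewis acid, and the route continues at step 14.

Further compounds
F1 | step 11 | cis-fused 5,7-dimethoxy-3-methylchroman-4-one, 2,3-annulated with the spiro cyclopentane | O=C1c2c(OC)cc(OC)cc2O[C@@H]2[C@@]1(C)CC[C@@]21C=C(C(C)C)CC[C@H]1C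
F2 | step 4 | (2R,5R)-2-methyl-5-(propan-2-yl)cyclohexan-1-one | C[C@@H]1CC[C@H](CC1=O)C(C)C
F3 | step 4 | (3S,6R)-6-methyl-3-(propan-2-yl)cyclohex-1-en-1-yl trifluoromethanesulfonate | C[C@@H]1CC[C@H](C=C1OS(=O)(=O)C(F)(F)F)C(C)C
F4 | step 4 | methyl (3S,6R)-6-methyl-3-(propan-2-yl)cyclohex-1-ene-1-carboxylate | C[C@@H]1CC[C@H](C=C1C(=O)OC)C(C)C
F5 | step 4 | methyl (1R,6R)-6-methyl-3-(propan-2-yl)-1-(prop-2-en-1-yl)cyclohex-2-ene-1-carboxylate | COC(=O)[C@@]1(CC=C)C=C(C(C)C)CC[C@H]1C
F6 | step 4 | (1R,6R)-6-methyl-3-(propan-2-yl)-1-(prop-2-en-1-yl)cyclohex-2-ene-1-carbaldehyde | O=C[C@@]1(CC=C)C=C(C(C)C)CC[C@H]1C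
F7 | step 13 | 6,8-dibromo derivative of 20 | CC(C)C[C@H]1c2c(OC)c(Br)c(OC)c(Br)c2O[C@@H]2[C@@]1(C)CC[C@@]21C=C(C(C)C)CC[C@H]1C
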